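The target is epigallocatechin gallate joined by a 4β→6 bond to (+)-gallocatechin. Everything rests on the lower pyran ring (ring F: O1, C2, C3, C4, C4a, C8a), whose aryl ether oxygen on benzylic C2 sits next to the C3 hydroxyl. That 1,2-relationship is made by a five-to-six ring expansion: a 2,3-dihydrobenzofuran carrying an exocyclic benzylic sulfonate passes through an aryloxiranium ion, so that the ring oxygen moves to the benzylic carbon and acetate enters at the old ring carbon, setting C2 and C3 by double inversion. The precursor comes from an asymmetric epoxidation and a 5-exo phenoxide opening. Bromine capping at C8 then directs the union with C4-activated benzylated EGCG to C6.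

Key step: step 6

Remarks: Upper unit = rings A (benzo), C (pyran), B (pyrogallol) plus the galloyl ester; lower unit = rings D (benzo), F (pyran), E (pyrogallol). Bn = benzyl. Assumption: the L-configured Shi ketone (enantiomer of the D-fructose-derived catalyst), used catalytically, is taken as purchasable or made from L-sorbose; compounds 1, 2, 4, 13 and 15 are commercial.

Step 1
Reactants: 1 3,4,5-tris(benzyloxy)benzaldehyde; 2 vinylmagnesium bromide
Product: 3 rac-1-[3,4,5-tris(benzyloxy)phenyl]prop-2-en-1-ol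
Conditions: 2 (1.2 equiv), THF, 0 °C; aq. NH4Cl
Reagents that add atoms: vinylmagnesium bromide (compound 2), C=C[Mg]Br
Why: Grignard 1,2-addition to the aldehyde gives an easily ionised allylic alcohol whose stereocentre is erased in step 2, so no control is needed.

Step 2
Reactants: 3 rac-1-[3,4,5-tris(benzyloxy)phenyl]prop-2-en-1-ol; 4 3,5-bis(benzyloxy)phenol
Product: 5 3,5-bis(benzyloxy)-2-[(2E)-3-(3,4,5-tris(benzyloxy)phenyl)prop-2-en-1-yl]phenol
Conditions: 4 (3 equiv), H2SO4 on SiO2 (cat.), CH2Cl2, 23 °C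
Reagents that add atoms: none
Why: Friedel–Crafts allylation, in which acid ionises 3 to the aryl-stabilised allyl cation and the phenol carbon ortho to the free OH attacks its terminus, should give the conjugated E-alkene.

Step 3
Reactants: 5 3,5-bis(benzyloxy)-2-[(2E)-3-(3,4,5-tris(benzyloxy)phenyl)prop-2-en-1-yl]phenol
Product: 6 {3,5-bis(benzyloxy)-2-[(2E)-3-(3,4,5-tris(benzyloxy)phenyl)prop-2-en-1-yl]phenoxy}(tert-butyl)dimethylsilane
Conditions: TBSCl, imidazole, DMF, 23 °C
Reagents that add atoms: tert-butyldimethylsilyl chloride, CC(C)(C)[Si](C)(C)Cl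
Why: Silylation masks the oxidisable phenol and keeps it from opening the epoxide before the ring-forming step.

Step 4
Reactants: 6 {3,5-bis(benzyloxy)-2-[(2E)-3-(3,4,5-tris(benzyloxy)phenyl)prop-2-en-1-yl]phenoxy}(tert-butyl)dimethylsilane
Product: 7 {3,5-bis(benzyloxy)-2-{[(2S,3S)-3-(3,4,5-tris(benzyloxy)phenyl)oxiran-2-yl]methyl}phenoxy}(tert-butyl)dimethylsilane
Conditions: L-configured Shi ketone (0.3 equiv), Oxone (2KHSO5·KHSO4·K2SO4), K2CO3, Bu4NHSO4, MeCN–CH2(OMe)2–aq. Na2B4O7 buffer, 0 °C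
Reagents that add atoms: Oxone (active salt KHSO5), [K+].[O-]S(=O)(=O)OO
Why: Shi asymmetric epoxidation, in which the chiral dioxirane from the L-configured ketone transfers oxygen through the spiro transition state to the face opposite to that chosen by the D-fructose-derived catalyst, should set both epoxide carbons as S.

Step 5
Reactants: 7 {3,5-bis(benzyloxy)-2-{[(2S,3S)-3-(3,4,5-tris(benzyloxy)phenyl)oxiran-2-yl]methyl}phenoxy}(tert-butyl)dimethylsilane
Product: 8 (S)-[(2R)-4,6-bis(benzyloxy)-2,3-dihydro-1-benzofuran-2-yl][3,4,5-tris(benzyloxy)phenyl]methanol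
Conditions: Bu4NF (1.1 equiv), THF, 0 → 23 °C; aq. NH4Cl
Reagents that add atoms: none
Why: Fluoride desilylation frees the phenoxide, which under basic, non-ionising conditions should open the epoxide in the 5-exo-tet mode at the proximal non-benzylic carbon with inversion (intramolecular SN2), making C2 of the dihydrobenzofuran R while the carbinol carbon keeps the S configuration of the epoxide.

Step 6
Reactants: 8 (S)-[(2R)-4,6-bis(benzyloxy)-2,3-dihydro-1-benzofuran-2-yl][3,4,5-tris(benzyloxy)phenyl]methanol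
Product: 11 (2R,3S)-5,7-bis(benzyloxy)-2-[3,4,5-tris(benzyloxy)phenyl]chroman-3-ol (penta-O-benzyl-(+)-gallocatechin), via benzylic mesylate 9 (not isolated), via 3-O-acetyl flavan 10 (not isolated)
Conditions: Ms2O (1.3 equiv), 2,6-lutidine, CH2Cl2, −40 °C; then Zn(OAc)2 (4 equiv), AcOH–THF–H2O, 50 °C; then K2CO3, MeOH, 23 °C
Reagents that add atoms: zinc diacetate Zn(OAc)2, CC(=O)[O-].CC(=O)[O-].[Zn+2] (acetate of 10; its oxygen remains as the C3 oxygen of 11); methanesulfonic anhydride, CS(=O)(=O)OS(C)(=O)=O (mesyl group of 9 only)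
Why: Mesylation turns the benzylic hydroxyl of 8 into a leaving group that the ring oxygen displaces from the back in a 3-exo-tet closure, giving a trans-disubstituted aryloxiranium ion; acetate (or water) then opens this ion at the former ring carbon C2 anti to oxygen, which is the endo mode of opening that enlarges the five-membered ring to the six-membered ring F. The closest known reaction type is the Zn(OAc)2-promoted ring expansion of 2-(1-sulfonyloxyalkyl) cyclic ethers through bicyclic oxiranium ions, and the same ion links 2-(1-hydroxyalkyl)dihydrobenzofurans with 3-substituted chromans. Both new stereocentres are set by the substrate: C2 (R) by inversion of the (S)-carbinol carbon through the intramolecular attack, and C3 (S) by inversion of (R)-C2 of the dihydrobenzofuran through the external acetate, so the 2,3-trans arrangement follows from the erythro precursor. The step needs site selectivity for capture at the non-benzylic carbon over the benzylic one and must avoid 1,2-hydride shift or elimination to a benzofuran. The 3,4,5-tris(benzyloxy)phenyl group secures this because any mesylate or acetate at the benzylic carbon re-ionises under Zn(OAc)2 in warm aqueous acetic acid and re-enters the oxiranium ion, whereas the secondary, non-benzylic C3 acetate 10 cannot, so the material funnels into the strain-relieved six-membered ring. The nucleophile-rich buffered medium keeps the lifetime of any open cation short, and mild methanolysis finally frees the 3-hydroxyl.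

Step 7
Reactants: 11 (2R,3S)-5,7-bis(benzyloxy)-2-[3,4,5-tris(benzyloxy)phenyl]chroman-3-ol
Product: 12 (2R,3S)-5,7-bis(benzyloxy)-8-bromo-2-[3,4,5-tris(benzyloxy)phenyl]chroman-3-ol
Conditions: NBS (1.0 equiv), CH2Cl2, −20 °C
Reagents that add atoms: N-bromosuccinimide, O=C1CCC(=O)N1Br
Why: Electrophilic aromatic bromination should take the more accessible activated position C8 of ring D (next to the ring oxygen) over C6 (between two benzyloxy groups), which caps C8 without touching a stereocentre.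

Step 8
Reactants: 13 (−)-epigallocatechin (2R,3R)
Product: 14 (2R,3R)-5,7-bis(benzyloxy)-2-[3,4,5-tris(benzyloxy)phenyl]chroman-3-ol (penta-O-benzyl-(−)-epigallocatechin)
Conditions: BnBr (5.5 equiv), K2CO3, DMF, 0 → 23 °C, N2
Reagents that add atoms: benzyl bromide, BrCc1ccccc1
Why: Williamson etherification, in which carbonate deprotonates only the five phenols, should benzylate them and leave the secondary 3-hydroxyl free and both stereocentres intact.

Step 9
Reactants: 14 (2R,3R)-5,7-bis(benzyloxy)-2-[3,4,5-tris(benzyloxy)phenyl]chroman-3-ol; 15 3,4,5-tris(benzyloxy)benzoic acid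
Product: 16 (2R,3R)-5,7-bis(benzyloxy)-2-[3,4,5-tris(benzyloxy)phenyl]chroman-3-yl 3,4,5-tris(benzyloxy)benzoate (octa-O-benzyl-EGCG)
Conditions: 15 (1.5 equiv), DCC (1.6 equiv), DMAP (0.3 equiv), CH2Cl2, 23 °C
Reagents that add atoms: 3,4,5-tris(benzyloxy)benzoic acid (compound 15), O=C(O)c1cc(OCc2ccccc2)c(OCc2ccccc2)c(OCc2ccccc2)c1
Why: Steglich esterification acylates the axial 3-hydroxyl through the acylpyridinium ion, and since the C3–O bond is not broken the 2,3-cis configuration is retained.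

Step 10
Reactants: 16 (2R,3R)-5,7-bis(benzyloxy)-2-[3,4,5-tris(benzyloxy)phenyl]chroman-3-yl 3,4,5-tris(benzyloxy)benzoate
Product: 17 (2R,3R)-5,7-bis(benzyloxy)-8-bromo-2-[3,4,5-tris(benzyloxy)phenyl]chroman-3-yl 3,4,5-tris(benzyloxy)benzoate
Conditions: NBS (1.05 equiv), CH2Cl2, −20 → 0 °C
Reagents that add atoms: N-bromosuccinimide, O=C1CCC(=O)N1Br
Why: Electrophilic bromination at C8 of ring A, the most nucleophilic and accessible arene position (the galloyl ring is deactivated by its ester), caps the site through which the electrophile would otherwise self-condense.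

Step 11
Reactants: 17 (2R,3R)-5,7-bis(benzyloxy)-8-bromo-2-[3,4,5-tris(benzyloxy)phenyl]chroman-3-yl 3,4,5-tris(benzyloxy)benzoate
Product: 18 (2R,3R,4S)-5,7-bis(benzyloxy)-8-bromo-4-(2-ethoxyethoxy)-2-[3,4,5-tris(benzyloxy)phenyl]chroman-3-yl 3,4,5-tris(benzyloxy)benzoate (4β-ether, 3,4-trans)
Conditions: DDQ (2 equiv), 2-ethoxyethanol (5 equiv), CH2Cl2, 23 °C
Reagents that add atoms: 2-ethoxyethanol, CCOCCO
Why: DDQ benzylic oxidation (hydride abstraction at C4 gives a cation stabilised by the 5- and 7-oxygens) with capture by the alcohol from the β face, anti to the 3-acyloxy and 2-aryl groups, should give the 3,4-trans C4 ether.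

Step 12
Reactants: 18 (2R,3R,4S)-5,7-bis(benzyloxy)-8-bromo-4-(2-ethoxyethoxy)-2-[3,4,5-tris(benzyloxy)phenyl]chroman-3-yl 3,4,5-tris(benzyloxy)benzoate; 12 (2R,3S)-5,7-bis(benzyloxy)-8-bromo-2-[3,4,5-tris(benzyloxy)phenyl]chroman-3-ol
Product: 19 8-bromo-octa-O-benzyl-EGCG-(4β→6)-8-bromo-penta-O-benzyl-(+)-gallocatechin (upper unit 2R,3R with the interflavan bond β and trans to the 3-O-galloyl group; lower unit 2R,3S)
Conditions: 12 (3 equiv, excess recovered), TMSOTf (0.5 equiv), CH2Cl2, −78 → −40 °C; Et3N quench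
Reagents that add atoms: none
Why: In this Lewis-acid-promoted SN1 Friedel–Crafts arylation, TMSOTf ionises the C4 ether to the benzylic cation (held on the α face as a dioxolanylium ion by the galloyl carbonyl), and C6 of 12, the only free ring D position, should attack from the β face to set C4 as 3,4-trans.

Step 13
Reactants: 19 8-bromo-octa-O-benzyl-EGCG-(4β→6)-8-bromo-penta-O-benzyl-(+)-gallocatechin
Product: 20 epigallocatechin 3-O-gallate-(4β→6)-gallocatechin (upper unit 2R,3R,4S; lower unit 2R,3S), CNP0271447.2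
Conditions: H2 (1 atm), Pd(OH)2/C, NaOAc (2.5 equiv), THF–MeOH–H2O, 23 °C; filtration, Sephadex LH-20
Reagents that add atoms: none
Why: Catalytic hydrogenolysis should cleave the thirteen benzyl ethers and both aryl C–Br bonds while the ester, the interflavan bond and all stereocentres stay untouched, with NaOAc buffering the HBr.

Compound list
1 | 3,4,5-tris(benzyloxy)benzaldehyde | O=Cc1cc(OCc2ccccc2)c(OCc2ccccc2)c(OCc2ccccc2)c1 | starting material
2 | vinylmagnesium bromide | C=C[Mg]Br | starting material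
3 | rac-1-[3,4,5-tris(benzyloxy)phenyl]prop-2-en-1-ol | C=CC(O)c1cc(OCc2ccccc2)c(OCc2ccccc2)c(OCc2ccccc2)c1 | intermediate
4 | 3,5-bis(benzyloxy)phenol | Oc1cc(OCc2ccccc2)cc(OCc2ccccc2)c1 | starting material
5 | 3,5-bis(benzyloxy)-2-[(2E)-3-(3,4,5-tris(benzyloxy)phenyl)prop-2-en-1-yl]phenol | Oc1cc(OCc2ccccc2)cc(OCc2ccccc2)c1C/C=C/c1cc(OCc2ccccc2)c(OCc2ccccc2)c(OCc2ccccc2)c1 | intermediate
6 | {3,5-bis(benzyloxy)-2-[(2E)-3-(3,4,5-tris(benzyloxy)phenyl)prop-2-en-1-yl]phenoxy}(tert-butyl)dimethylsilane | CC(C)(C)[Si](C)(C)Oc1cc(OCc2ccccc2)cc(OCc2ccccc2)c1C/C=C/c1cc(OCc2ccccc2)c(OCc2ccccc2)c(OCc2ccccc2)c1 | intermediate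
7 | {3,5-bis(benzyloxy)-2-{[(2S,3S)-3-(3,4,5-tris(benzyloxy)phenyl)oxiran-2-yl]methyl}phenoxy}(tert-butyl)dimethylsilane | CC(C)(C)[Si](C)(C)Oc1cc(OCc2ccccc2)cc(OCc2ccccc2)c1C[C@@H]1O[C@H]1c1cc(OCc2ccccc2)c(OCc2ccccc2)c(OCc2ccccc2)c1 | intermediate
8 | (S)-[(2R)-4,6-bis(benzyloxy)-2,3-dihydro-1-benzofuran-2-yl][3,4,5-tris(benzyloxy)phenyl]methanol | O[C@@H](c1cc(OCc2ccccc2)c(OCc2ccccc2)c(OCc2ccccc2)c1)[C@H]1Cc2c(OCc3ccccc3)cc(OCc3ccccc3)cc2O1 | intermediate
9 | (S)-[(2R)-4,6-bis(benzyloxy)-2,3-dihydro-1-benzofuran-2-yl][3,4,5-tris(benzyloxy)phenyl]methyl methanesulfonate | CS(=O)(=O)O[C@@H](c1cc(OCc2ccccc2)c(OCc2ccccc2)c(OCc2ccccc2)c1)[C@H]1Cc2c(OCc3ccccc3)cc(OCc3ccccc3)cc2O1 | intermediate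
10 | (2R,3S)-5,7-bis(benzyloxy)-2-[3,4,5-tris(benzyloxy)phenyl]chroman-3-yl acetate | CC(=O)O[C@H]1Cc2c(OCc3ccccc3)cc(OCc3ccccc3)cc2O[C@@H]1c1cc(OCc2ccccc2)c(OCc2ccccc2)c(OCc2ccccc2)c1 | intermediate
11 | (2R,3S)-5,7-bis(benzyloxy)-2-[3,4,5-tris(benzyloxy)phenyl]chroman-3-ol (penta-O-benzyl-(+)-gallocatechin) | O[C@H]1Cc2c(OCc3ccccc3)cc(OCc3ccccc3)cc2O[C@@H]1c1cc(OCc2ccccc2)c(OCc2ccccc2)c(OCc2ccccc2)c1 | intermediate
12 | (2R,3S)-5,7-bis(benzyloxy)-8-bromo-2-[3,4,5-tris(benzyloxy)phenyl]chroman-3-ol | O[C@H]1Cc2c(OCc3ccccc3)cc(OCc3ccccc3)c(Br)c2O[C@@H]1c1cc(OCc2ccccc2)c(OCc2ccccc2)c(OCc2ccccc2)c1 | intermediate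
13 | (−)-epigallocatechin (2R,3R) | O[C@@H]1Cc2c(O)cc(O)cc2O[C@@H]1c1cc(O)c(O)c(O)c1 | starting material
14 | (2R,3R)-5,7-bis(benzyloxy)-2-[3,4,5-tris(benzyloxy)phenyl]chroman-3-ol (penta-O-benzyl-(−)-epigallocatechin) | O[C@@H]1Cc2c(OCc3ccccc3)cc(OCc3ccccc3)cc2O[C@@H]1c1cc(OCc2ccccc2)c(OCc2ccccc2)c(OCc2ccccc2)c1 | intermediate
15 | 3,4,5-tris(benzyloxy)benzoic acid | O=C(O)c1cc(OCc2ccccc2)c(OCc2ccccc2)c(OCc2ccccc2)c1 | starting material
16 | (2R,3R)-5,7-bis(benzyloxy)-2-[3,4,5-tris(benzyloxy)phenyl]chroman-3-yl 3,4,5-tris(benzyloxy)benzoate (octa-O-benzyl-EGCG) | O=C(O[C@@H]1Cc2c(OCc3ccccc3)cc(OCc3ccccc3)cc2O[C@@H]1c1cc(OCc2ccccc2)c(OCc2ccccc2)c(OCc2ccccc2)c1)c1cc(OCc2ccccc2)c(OCc2ccccc2)c(OCc2ccccc2)c1 | intermediate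
17 | (2R,3R)-5,7-bis(benzyloxy)-8-bromo-2-[3,4,5-tris(benzyloxy)phenyl]chroman-3-yl 3,4,5-tris(benzyloxy)benzoate | O=C(O[C@@H]1Cc2c(OCc3ccccc3)cc(OCc3ccccc3)c(Br)c2O[C@@H]1c1cc(OCc2ccccc2)c(OCc2ccccc2)c(OCc2ccccc2)c1)c1cc(OCc2ccccc2)c(OCc2ccccc2)c(OCc2ccccc2)c1 | intermediate
18 | (2R,3R,4S)-5,7-bis(benzyloxy)-8-bromo-4-(2-ethoxyethoxy)-2-[3,4,5-tris(benzyloxy)phenyl]chroman-3-yl 3,4,5-tris(benzyloxy)benzoate | O=C(O[C@@H]1[C@@H](OCCOCC)c2c(OCc3ccccc3)cc(OCc3ccccc3)c(Br)c2O[C@@H]1c1cc(OCc2ccccc2)c(OCc2ccccc2)c(OCc2ccccc2)c1)c1cc(OCc2ccccc2)c(OCc2ccccc2)c(OCc2ccccc2)c1 | intermediate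
19 | 8-bromo-octa-O-benzyl-EGCG-(4β→6)-8-bromo-penta-O-benzyl-(+)-gallocatechin | O=C(O[C@@H]1[C@@H](c2c(OCc4ccccc4)c(Br)c3c(c2OCc4ccccc4)C[C@H](O)[C@@H](c4cc(OCc5ccccc5)c(OCc5ccccc5)c(OCc5ccccc5)c4)O3)c2c(OCc3ccccc3)cc(OCc3ccccc3)c(Br)c2O[C@@H]1c1cc(OCc2ccccc2)c(OCc2ccccc2)c(OCc2ccccc2)c1)c1cc(OCc2ccccc2)c(OCc2ccccc2)c(OCc2ccccc2)c1 | intermediate
20 | epigallocatechin 3-O-gallate-(4β→6)-gallocatechin (upper 2R,3R,4S; lower 2R,3S) | O=C(O[C@@H]1[C@@H](c2c(O)cc3c(c2O)C[C@H](O)[C@@H](c2cc(O)c(O)c(O)c2)O3)c2c(O)cc(O)cc2O[C@@H]1c1cc(O)c(O)c(O)c1)c1cc(O)c(O)c(O)c1 | target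

Total step count: 13. Longest linear sequence: 9 steps (steps 1–7, 12, 13).

Steps most likely to fail

Step 6. The oxiranium ion may be captured at the benzylic carbon without re-ionisation, so the material stalls in the five-membered series, or the benzylic cation may escape by 1,2-hydride shift and proton loss, which aromatises the ring to a benzofuran. The fallback sets out from 8 and returns at 11; it replaces the oxygen nucleophile by a chloride relay and brings in the C3 oxygen by hydroboration. SOCl2 and pyridine in CH2Cl2 at 0 °C, followed by catalytic ZnCl2 at 23 °C, should convert 8 under thermodynamic control through the same aryloxiranium ion into the ring-expanded (2R,3S)-3-chloro-5,7-bis(benzyloxy)-2-[3,4,5-tris(benzyloxy)phenyl]chroman F1, because a benzylic chloride re-ionises readily whereas the secondary chloride at C3 does not. DBU in toluene at 80 °C should then remove HCl by anti elimination across C3–C4 (axial H-4 in the diaxial conformer; H-2 is cis to the chloride and cannot be lost in this way) to give the flav-3-ene (2S)-5,7-bis(benzyloxy)-2-[3,4,5-tris(benzyloxy)phenyl]-2H-chromene F2, in which C2 is untouched and only the descriptor changes by priority. Hydroboration–oxidation (BH3·THF, 0 °C; then NaOH, H2O2), with boron adding to C3 anti to the C2 aryl group, should give 11.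

Step 12. The hindered C6 of 12, flanked by two benzyloxy groups, may attack so slowly that the C4 cation is consumed by self-condensation at C6 of a second molecule of 18 or by acid-promoted scrambling of the interflavan bond. The fallback sets out from 18 and returns at 19; it exchanges the oxygen leaving group for a thioether that the thiophilic salt AgBF4 activates irreversibly under non-acidic conditions. 2-Mercaptobenzothiazole and BF3·OEt2 in CH2Cl2 at −40 °C should convert 18 into (2R,3S,4S)-4-(1,3-benzothiazol-2-ylsulfanyl)-5,7-bis(benzyloxy)-8-bromo-2-[3,4,5-tris(benzyloxy)phenyl]chroman-3-yl 3,4,5-tris(benzyloxy)benzoate F3 (3,4-trans), and AgBF4 in THF–CH2Cl2 at 0 °C with 12 (2 equiv) should then give 19.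

Step 11. Hydride abstraction from C4 may be slowed by the bromine and the 3-O-acyl group, so that DDQ attacks benzyl ether CH2 groups or over-oxidises. The fallback sets out from 16 and returns at 18; it reverses the order of oxidation and capping. DDQ and 2-ethoxyethanol in CH2Cl2 at 23 °C should oxidise the more electron-rich, unbrominated 16 to (2R,3R,4S)-5,7-bis(benzyloxy)-4-(2-ethoxyethoxy)-2-[3,4,5-tris(benzyloxy)phenyl]chroman-3-yl 3,4,5-tris(benzyloxy)benzoate F4, and NBS in CH2Cl2 at −20 °C should then brominate C8 of this ether to give 18.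

Further compounds
F1 | step 6 | (2R,3S)-3-chloro-5,7-bis(benzyloxy)-2-[3,4,5-tris(benzyloxy)phenyl]chroman | Cl[C@H]1Cc2c(OCc3ccccc3)cc(OCc3ccccc3)cc2O[C@@H]1c1cc(OCc2ccccc2)c(OCc2ccccc2)c(OCc2ccccc2)c1
F2 | step 6 | (2S)-5,7-bis(benzyloxy)-2-[3,4,5-tris(benzyloxy)phenyl]-2H-chromene | C1=Cc2c(OCc3ccccc3)cc(OCc3ccccc3)cc2O[C@@H]1c1cc(OCc2ccccc2)c(OCc2ccccc2)c(OCc2ccccc2)c1
F3 | step 12 | (2R,3S,4S)-4-(1,3-benzothiazol-2-ylsulfanyl)-5,7-bis(benzyloxy)-8-bromo-2-[3,4,5-tris(benzyloxy)phenyl]chroman-3-yl 3,4,5-tris(benzyloxy)benzoate | O=C(O[C@@H]1[C@@H](Sc2nc3ccccc3s2)c2c(OCc3ccccc3)cc(OCc3ccccc3)c(Br)c2O[C@@H]1c1cc(OCc2ccccc2)c(OCc2ccccc2)c(OCc2ccccc2)c1)c1cc(OCc2ccccc2)c(OCc2ccccc2)c(OCc2ccccc2)c1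
F4 | step 11 | (2R,3R,4S)-5,7-bis(benzyloxy)-4-(2-ethoxyethoxy)-2-[3,4,5-tris(benzyloxy)phenyl]chroman-3-yl 3,4,5-tris(benzyloxy)benzoate | O=C(O[C@@H]1[C@@H](OCCOCC)c2c(OCc3ccccc3)cc(OCc3ccccc3)cc2O[C@@H]1c1cc(OCc2ccccc2)c(OCc2ccccc2)c(OCc2ccccc2)c1)c1cc(OCc2ccccc2)c(OCc2ccccc2)c(OCc2ccccc2)c1
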